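Amounts first: the violet flask starts with 0.10 M of each mirror-image substrate, and I follow how far the two amounts part by 5.0 min. The excess is c(right-handed substrate) minus c(left-handed substrate), divided by their sum.

| setting | violet | red | flask |
|---|---|---|---|
| left-handed substrate | 0.10 M | 0.050 M | 0.10 M |
| right-handed substrate | 0.10 M | 0.050 M | 0.10 M |
| partner | 0.30 M | 0.30 M | 0.300 M |
| precatalyst | 12 mM | 12 mM | 12 mM |
| remark | the very flask that is asked about, followed so far | run made earlier |  |
| time |  |  | 5.0 min |

| run | time / min | right-handed substrate / % | left-handed substrate / % |
|---|---|---|---|
| violet | 0.200 | 39.1 | 19.1 |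
| violet | 0.500 | 30.8 | 4.0 |
| violet | 1.00 | 27.2 | 1.4 |
| violet | 2.50 | 23.9 | 0.4 |
| red | 0.250 | 32.2 | 9.8 |
| red | 0.667 | 20.1 | 0.4 |
| red | 1.50 | 11.2 | 0 |
| red | 4.00 | 5.8 | 0.3 |

(scatter of a reading: 0.5 percentage points)

- whether the excess of right-handed substrate over left-handed substrate among what is left of the two reaches 80% by 5.0 min (no / yes)
- the highest excess of right-handed substrate over left-handed substrate among what is left of the two up to 5.0 min

- free catalyst is single-handed; left-handed substrate and right-handed substrate are mirror images of each other, charged as a racemate, each of them at the stated concentration
- the numbers in the tables scatter with a standard deviation of 0.5 percentage points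

The free catalyst is single-handed and takes both substrates. I assume each substrate falls in proportion to its own amount, with one shared factor for catalyst and partner. Dividing one rate by the other then removes time and that factor.

Each substrate is half of the total charged. So the violet readings at 0.500 min give 5.21. This is the selectivity factor: the logarithm of the fraction of left-handed substrate remaining, divided by the same logarithm for right-handed substrate.

An excess of 80% means one ratio of the two amounts. With my factor, it needs right-handed substrate at 29.7% of the total charged. The violet reading is 30.8% at 0.500 min and 27.2% at 1.00 min, and the second is lower than that level. So my answer is yes.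

For the top, I apply the same factor to the last right-handed reading, 23.9%. That gives left-handed substrate 1.07% and an excess of 91.5%. The left-handed reading there is 0.4%, lower than my figure, with a scatter of 0.5 points. So I take 91.5% as a low estimate.

The forecast answers yes and puts the top at 97.5%, higher than my figure, judging that “After 2.5 min little further change is likely”.

The violet flask gives yes and a top of 99.2%, higher than the forecast.

    free catalyst + left-handed substrate ⇌ catalyst intermediate A (K = 28.0 L mol⁻¹, k = 27.0 L mol⁻¹ s⁻¹)
    free catalyst + right-handed substrate ⇌ catalyst intermediate B (K = 3.70 L mol⁻¹, k = 120 L mol⁻¹ s⁻¹)
    partner + catalyst intermediate A → free catalyst + left-handed product (k = 20.0 L mol⁻¹ s⁻¹)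
    partner + catalyst intermediate B → free catalyst + right-handed product (k = 9.20 L mol⁻¹ s⁻¹)
    2 partner → self-condensation product (k = 0.140 L mol⁻¹ s⁻¹)
    partner + precatalyst → free catalyst + spent reagent (k = 0.710 L mol⁻¹ s⁻¹)

 At 5.00 min, left-handed substrate has 0.18% of its charge left and right-handed substrate 46%. The same quotient of logarithms gives 8.14 for these two amounts. On the red flask at 0.667 min, the right-handed reading 20.1% and my 5.21 give left-handed substrate 0.433%, and the reading is 0.4%.

The runs come from a simulation with constants of no real substance; the scatter is artificial.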